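**Strategy.** Ring B of the target benzophenone is an orcinol unit: C1 carries the aroyl carbonyl, C2 the methyl group, C4 and C6 the oxygens. This 1,3-dioxygenation lets ring B be cut back to a 5-methylcyclohexane-1,3-dione, built from a ring A aroylacetone and methyl crotonate. In one operation a Michael addition forms C1–C2 and a Claisen closure forms C4–C5, fixing the aroyl group beside the methyl-bearing carbon. The precursor is a 1-arylbutane-1,3-dione whose ring A already holds chlorine, both methoxy groups and a MOM-masked C2 hydroxyl. Dehydrogenation, MOM protection of the C4 hydroxyl, methylation at C6 and one acid step finish the synthesis.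

Key step: step 4

Remark on the chemistry: 2-chloro-3,5-dimethoxyphenol is assumed to be a purchasable building block. The target is achiral; the two sp3 centres that appear in 10 and 11 are carried as racemic diastereomer mixtures and disappear on aromatization. Ring A is the chlorinated ring (C1 carbonyl-bearing, C2 OH, C3 Cl, C4 and C6 OMe); ring B is the methylated ring (C1 carbonyl-bearing, C2 CH3, C4 OH, C6 OMe). Compound 11 is drawn as the triketone although it should exist largely as enol tautomers.

**Route**

Step 1
Reactants: 1 2-chloro-3,5-dimethoxyphenol; 2 acetic anhydride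
Product: 5 1-(3-chloro-2-hydroxy-4,6-dimethoxyphenyl)ethan-1-one, via aryl acetate 3 (not isolated), via difluoroboron chelate 4 (not isolated)
Conditions: Ac2O (1.2 equiv), BF3·OEt2 (3 equiv), 90 °C; then EtOH/H2O, 70 °C
Reagents that add atoms: none
Why: One-pot O-acetylation and BF3-promoted Fries rearrangement should deliver the acetyl group to C6 of 1, the only free position ortho to the hydroxyl, because the ortho-hydroxy ketone is trapped as the six-membered BF2 chelate 4 whereas the position between the two methoxy groups is more hindered and gains no chelation; aqueous ethanol then hydrolyses the chelate.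

Step 2
Reactants: 5 1-(3-chloro-2-hydroxy-4,6-dimethoxyphenyl)ethan-1-one
Product: 6 1-[3-chloro-4,6-dimethoxy-2-(methoxymethoxy)phenyl]ethan-1-one
Conditions: NaH (1.1 equiv), DMF, 0 °C; then MOMCl, 0 °C to rt
Reagents that add atoms: chloromethyl methyl ether (MOMCl), COCCl
Why: Williamson ether synthesis, in which NaH turns the chelated phenol (far more acidic than the acetyl CH3) into its sodium phenoxide, which should displace chloride from MOMCl at oxygen to give the base-stable acetal needed for steps 3 and 4.

Step 3
Reactants: 6 1-[3-chloro-4,6-dimethoxy-2-(methoxymethoxy)phenyl]ethan-1-one; 7 ethyl acetate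
Product: 8 1-[3-chloro-4,6-dimethoxy-2-(methoxymethoxy)phenyl]butane-1,3-dione
Conditions: NaH (3 equiv), EtOAc (excess), THF, reflux; then AcOH, H2O, 0 °C
Reagents that add atoms: none
Why: Crossed Claisen condensation, in which the sodium enolate of methyl ketone 6 is acylated at carbon by ethyl acetate and the equilibrium is drawn forward by deprotonation of the β-diketone, while the MOM acetal, the aryl chloride and the methyl ethers are inert to NaH.

Step 4
Reactants: 8 1-[3-chloro-4,6-dimethoxy-2-(methoxymethoxy)phenyl]butane-1,3-dione; 9 methyl (E)-but-2-enoate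
Product: 11 4-[3-chloro-4,6-dimethoxy-2-(methoxymethoxy)benzoyl]-5-methylcyclohexane-1,3-dione (racemic), via Michael adduct 10 (not isolated)
Conditions: NaOMe (2.5 equiv), 9 (1.5 equiv), MeOH, reflux; then cold aq AcOH to pH 5
Reagents that add atoms: none
Why: Methoxide converts 8 into its diketonate, which adds through the central carbon to the β-carbon of 9 (Michael addition, ring B bond C1–C2) to give 10, and reversible enolization of the acetyl methyl group of 10 then lets that carbon attack the ester carbonyl with loss of methoxide (Claisen acylation, ring B bond C4–C5). The closest known reaction type is the Michael–Claisen annulation of acetoacetates or acetylacetone with crotonates, which gives dihydroorsellinates and 4-acyl-5-methylcyclohexane-1,3-diones. The one ring formed, carbocyclic ring B, closes in the 6-exo-trig mode, and the closure becomes irreversible because the acidic cyclic 1,3-dione is deprotonated at once and is the thermodynamic sink of all preceding equilibria. The two new sp3 centres (ring B C1 and C2) are not controlled: they form as racemates, the epimerizable C1 should settle trans to the methyl group, and both are erased in step 5. The selectivity required is regiochemical and is secured by the substrate, since only the acetyl side of the diketone carries enolizable hydrogens and the ring can therefore close in one direction only, placing the aroyl group on the carbon next to the methyl-bearing one. Retro-Claisen deacetylation of the congested adduct by methoxide is the competing path; it is countered by the fast intramolecular closure and the excess of 9, and the mild acetic acid quench spares the MOM acetal.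

Step 5
Reactants: 11 4-[3-chloro-4,6-dimethoxy-2-(methoxymethoxy)benzoyl]-5-methylcyclohexane-1,3-dione
Product: 12 [3-chloro-4,6-dimethoxy-2-(methoxymethoxy)phenyl](2,4-dihydroxy-6-methylphenyl)methanone
Conditions: DDQ (1.1 equiv), 1,4-dioxane, 80 °C
Reagents that add atoms: none
Why: Quinone dehydrogenation, in which the dienol form of 11 should transfer hydride from the methyl-bearing ring B C2–H to DDQ to give an oxygen-stabilized cyclohexadienyl cation that loses a proton and ends as the resorcinol, driven by aromatization, while the MOM acetal, aryl chloride and methyl ethers are inert to DDQ.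

Step 6
Reactants: 12 [3-chloro-4,6-dimethoxy-2-(methoxymethoxy)phenyl](2,4-dihydroxy-6-methylphenyl)methanone
Product: 13 [3-chloro-4,6-dimethoxy-2-(methoxymethoxy)phenyl][2-hydroxy-4-(methoxymethoxy)-6-methylphenyl]methanone
Conditions: MOMCl (1.05 equiv), iPr2NEt, CH2Cl2, 0 °C
Reagents that add atoms: chloromethyl methyl ether (MOMCl), COCCl
Why: Chemoselective O-alkylation, since the ring B C4 hydroxyl para to the ketone is the more acidic and the only unchelated phenol whereas the C6 hydroxyl is held in a hydrogen bond to the carbonyl oxygen, so one equivalent of MOMCl with a hindered amine at 0 °C should react at C4–OH only.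

Step 7
Reactants: 13 [3-chloro-4,6-dimethoxy-2-(methoxymethoxy)phenyl][2-hydroxy-4-(methoxymethoxy)-6-methylphenyl]methanone
Product: 14 [3-chloro-4,6-dimethoxy-2-(methoxymethoxy)phenyl][2-methoxy-4-(methoxymethoxy)-6-methylphenyl]methanone
Conditions: MeI, K2CO3, DMF, 40 °C
Reagents that add atoms: iodomethane (MeI), CI
Why: Williamson methylation, in which K2CO3 in DMF should break the hydrogen bond of the remaining C6 phenol and its phenoxide is methylated at oxygen, every other oxygen being capped.

Step 8
Reactants: 14 [3-chloro-4,6-dimethoxy-2-(methoxymethoxy)phenyl][2-methoxy-4-(methoxymethoxy)-6-methylphenyl]methanone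
Product: 15 (3-chloro-2-hydroxy-4,6-dimethoxyphenyl)(4-hydroxy-2-methoxy-6-methylphenyl)methanone
Conditions: aq HCl (3 M), MeOH, 50 °C
Reagents that add atoms: none
Why: Acid-catalysed acetal cleavage (transacetalization to dimethoxymethane in methanol) should remove both MOM groups in one operation, while the aryl methyl ethers, the aryl chloride and the diaryl ketone are stable to dilute HCl at this temperature.

**Compound list**

1 | 2-chloro-3,5-dimethoxyphenol | COc1cc(O)c(Cl)c(OC)c1 | starting material
2 | acetic anhydride | CC(=O)OC(C)=O | starting material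
3 | 2-chloro-3,5-dimethoxyphenyl acetate | CC(=O)Oc1cc(OC)cc(OC)c1Cl | intermediate (not isolated)
4 | O,O-difluoroboron chelate of 1-(3-chloro-2-hydroxy-4,6-dimethoxyphenyl)ethan-1-one (phenolate and ketone oxygens bound to BF2) | CC1=[O+][B-](F)(F)Oc2c(Cl)c(OC)cc(OC)c12 | intermediate (not isolated)
5 | 1-(3-chloro-2-hydroxy-4,6-dimethoxyphenyl)ethan-1-one | CC(=O)c1c(O)c(Cl)c(OC)cc1OC | intermediate
6 | 1-[3-chloro-4,6-dimethoxy-2-(methoxymethoxy)phenyl]ethan-1-one | COCOc1c(Cl)c(OC)cc(OC)c1C(C)=O | intermediate
7 | ethyl acetate | CCOC(C)=O | starting material
8 | 1-[3-chloro-4,6-dimethoxy-2-(methoxymethoxy)phenyl]butane-1,3-dione | COCOc1c(Cl)c(OC)cc(OC)c1C(=O)CC(C)=O | intermediate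
9 | methyl (E)-but-2-enoate (methyl crotonate) | C/C=C/C(=O)OC | starting material
10 | methyl 4-acetyl-5-[3-chloro-4,6-dimethoxy-2-(methoxymethoxy)phenyl]-3-methyl-5-oxopentanoate (racemic diastereomer mixture) | COCOc1c(Cl)c(OC)cc(OC)c1C(=O)C(C(C)=O)C(C)CC(=O)OC | intermediate (not isolated)
11 | 4-[3-chloro-4,6-dimethoxy-2-(methoxymethoxy)benzoyl]-5-methylcyclohexane-1,3-dione (racemic, relative configuration not controlled, trans expected) | COCOc1c(Cl)c(OC)cc(OC)c1C(=O)C1C(C)CC(=O)CC1=O | intermediate
12 | [3-chloro-4,6-dimethoxy-2-(methoxymethoxy)phenyl](2,4-dihydroxy-6-methylphenyl)methanone | COCOc1c(Cl)c(OC)cc(OC)c1C(=O)c1c(C)cc(O)cc1O | intermediate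
13 | [3-chloro-4,6-dimethoxy-2-(methoxymethoxy)phenyl][2-hydroxy-4-(methoxymethoxy)-6-methylphenyl]methanone | COCOc1c(Cl)c(OC)cc(OC)c1C(=O)c1c(C)cc(OCOC)cc1O | intermediate
14 | [3-chloro-4,6-dimethoxy-2-(methoxymethoxy)phenyl][2-methoxy-4-(methoxymethoxy)-6-methylphenyl]methanone | COCOc1c(Cl)c(OC)cc(OC)c1C(=O)c1c(C)cc(OCOC)cc1OC | intermediate
15 | (3-chloro-2-hydroxy-4,6-dimethoxyphenyl)(4-hydroxy-2-methoxy-6-methylphenyl)methanone (achiral) | COc1cc(OC)c(C(=O)c2c(C)cc(O)cc2OC)c(O)c1Cl | target

**Totals**

Total step count: 8
Longest linear sequence: 8 steps (1 to 15)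

**Steps most likely to fail**

Step 4. The conjugate addition of the hindered, stabilized diketonate to a β-substituted acrylate may be slow and reversible, so that methoxide-induced deacetylation (retro-Claisen cleavage) of 8 or of the adduct overtakes ring closure. The fallback sets out from 8 and comes back at 11, forming the same two ring B bonds with a far more electrophilic acceptor. Compound 8 is added to purchased diethyl ethylidenemalonate (CC=C(C(=O)OCC)C(=O)OCC) with catalytic DBU in THF at room temperature, which should give diethyl 2-{3-acetyl-4-[3-chloro-4,6-dimethoxy-2-(methoxymethoxy)phenyl]-4-oxobutan-2-yl}propanedioate F1. NaOEt in EtOH at room temperature then closes the ring by Claisen acylation of the acetyl methyl group onto one malonate ester to give ethyl 3-[3-chloro-4,6-dimethoxy-2-(methoxymethoxy)benzoyl]-2-methyl-4,6-dioxocyclohexane-1-carboxylate F2. Krapcho dealkoxycarbonylation (LiCl, wet DMSO, 120 °C) removes the extra ester under neutral conditions and returns the route to 11.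

Step 5. Hydride transfer from the strongly hydrogen-bonded enol may be sluggish, or the electron-rich resorcinol may be oxidized further by the quinone, and the acidic hydroquinone by-product may start to erode the ring A acetal. The fallback sets out from 11 and comes back at 12 by a catalytic aerobic dehydrogenation: Pd(OCOCF3)2 (5 mol %), 2-(dimethylamino)pyridine (10 mol %), O2 (1 atm), DMSO, 80 °C. It should proceed through a carbon-bound palladium enolate at ring B C1 and β-hydride elimination of the C2 hydrogen, with divalent palladium regenerated by dioxygen. No stoichiometric oxidant or acid is present, and no compound outside the list is formed (F0).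

Step 1. The acyl group may migrate to the position para to the hydroxyl (between the two methoxy groups), or the Lewis acid may cleave the methyl ether next to the new ketone. The fallback sets out from 1 and comes back at 6 with a strictly ortho-directed C1 unit. Formylation of 1 with MgCl2, Et3N and paraformaldehyde in MeCN at reflux (the magnesium phenoxide delivers formaldehyde only to the free ortho position) should give 3-chloro-2-hydroxy-4,6-dimethoxybenzaldehyde F3. NaH and MOMCl in DMF give 3-chloro-4,6-dimethoxy-2-(methoxymethoxy)benzaldehyde F4. MeMgBr in THF at 0 °C gives racemic 1-[3-chloro-4,6-dimethoxy-2-(methoxymethoxy)phenyl]ethan-1-ol F5, and oxidation with Dess–Martin periodinane in CH2Cl2 gives 6.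

**Further compounds**

F1 | step 4 | diethyl 2-{3-acetyl-4-[3-chloro-4,6-dimethoxy-2-(methoxymethoxy)phenyl]-4-oxobutan-2-yl}propanedioate (racemic diastereomer mixture) | COCOc1c(Cl)c(OC)cc(OC)c1C(=O)C(C(C)=O)C(C)C(C(=O)OCC)C(=O)OCC
F2 | step 4 | ethyl 3-[3-chloro-4,6-dimethoxy-2-(methoxymethoxy)benzoyl]-2-methyl-4,6-dioxocyclohexane-1-carboxylate (racemic diastereomer mixture) | COCOc1c(Cl)c(OC)cc(OC)c1C(=O)C1C(C)C(C(=O)OCC)C(=O)CC1=O
F0 | step 5 | none | none
F3 | step 1 | 3-chloro-2-hydroxy-4,6-dimethoxybenzaldehyde | O=Cc1c(O)c(Cl)c(OC)cc1OC
F4 | step 1 | 3-chloro-4,6-dimethoxy-2-(methoxymethoxy)benzaldehyde | COCOc1c(Cl)c(OC)cc(OC)c1C=O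
F5 | step 1 | racemic 1-[3-chloro-4,6-dimethoxy-2-(methoxymethoxy)phenyl]ethan-1-ol | COCOc1c(Cl)c(OC)cc(OC)c1C(C)O
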